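Which flask leads in the share of target in target plus over-reaction product at the end? I answered by keeping books on the reagent.

in all of them: catalyst 10 mM
- Saturday's: starting material 0.50 M; reagent 0.40 M; run made earlier
- Friday's: starting material 0.50 M; reagent 0.56 M; run made earlier
- Sunday's: starting material 0.50 M; reagent 0.88 M; run made earlier
- epsilon: starting material 0.50 M (in portions, 2, over 6.0 d); reagent 0.400 M; first portion at the start, last at 6.0 d; time 8.0 d
- theta: starting material 0.50 M; reagent 0.400 M; everything together at the start; time 8.0 d
- beta: starting material 0.50 M; reagent 0.400 M (fed, over 6.0 d); all else is in the flask from the start; the feed brings no volume worth counting; time 8.0 d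
- alpha: starting material 0.50 M (fed, over 6.0 d); reagent 0.400 M; all else is in the flask from the start; the feed brings no volume worth counting; time 8.0 d

| run | time / d | target / % | over-reaction product / % | starting material / % |
|---|---|---|---|---|
| Saturday's | 0.417 | 9 | 0 | 90 |
| Saturday's | 0.625 | 14 | 1 | 85 |
| Saturday's | 0.833 | 14 | 3 | 80 |
| Saturday's | 1.25 | 22 | 4 | 75 |
| Saturday's | 2.08 | 26 | 11 | 63 |
| Saturday's | 3.00 | 28 | 17 | 53 |
| Saturday's | 5.00 | 26 | 32 | 39 |
| Friday's | 0.625 | 19 | 3 | 80 |
| Friday's | 1.25 | 28 | 4 | 65 |
| Friday's | 2.08 | 38 | 17 | 49 |
| Friday's | 3.00 | 36 | 25 | 38 |
| Friday's | 4.00 | 35 | 34 | 29 |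
| Friday's | 5.00 | 33 | 45 | 20 |
| Sunday's | 0.625 | 28 | 4 | 68 |
| Sunday's | 1.25 | 43 | 9 | 45 |
| Sunday's | 2.08 | 53 | 20 | 28 |
| Sunday's | 3.00 | 48 | 32 | 14 |
| Sunday's | 4.00 | 47 | 50 | 5 |
| Sunday's | 5.00 | 40 | 62 | 3 |

(standard deviation of a reading: 1.5 percentage points)

- what was read earlier has a scatter of 1.5 percentage points, one standard deviation
- reactions considered so far: starting material + reagent + catalyst -> target + catalyst; target -> over-reaction product

- which flask leads in share of target in target plus over-reaction product ("all alike" within 1.5 percentage points) (epsilon / theta / beta / alpha / all alike)
- share of target in target plus over-reaction product at the end, epsilon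
- share of target in target plus over-reaction product at the end, theta
- share of target in target plus over-reaction product at the end, beta
- share of target in target plus over-reaction product at the end, alpha

In the four flasks the reagent was the limiting reagent, 0.400 M against 0.50 M of starting material, so each mole of it had three possible entries: free, in target, or in over-reaction product. Each mole of starting material lost takes one of reagent. In Saturday's run, therefore, free reagent had fallen to 0.0950 M at 5.00 d, which as a pseudo-first-order decay means an average frequency of 0.288 d⁻¹. In Friday's run the over-reaction product gained 20 percentage points between 3.00 d and 5.00 d on about 34.5 % of target, a frequency of 0.290 d⁻¹. These two readings matched within their scatter, so I carried their mean, λ = 0.289 d⁻¹, the clock: my estimate of the frequency at which free reagent becomes target and target becomes over-reaction product.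

For theta, with t the time since the start and x = λt, free reagent is e^(−x) of its charge and target x·e^(−x), so the share is x/(e^x − 1), which I reckoned for 8.0 d as 25.5 %. For beta, the books stood at 0.190 M free and 0.119 M in target when the feed ended. After the remaining 2.00 d they closed at 0.107 M free, 0.129 M in target and, as the remainder of 0.400 M, 0.165 M in over-reaction product, a share of 43.8 %. Putting that answer back, the books of beta left 41.4 % of the starting material at the end, and Saturday's frequency had been read over the fall to 39 %, so for beta I kept λ. Epsilon and alpha, which bring part of the starting material in late, I did not reckon with λ; I expected them between theta and beta.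

The forecast said beta, with epsilon 31 %, theta 23 %, beta 41 % and alpha 33 %: “Beta leads, though with lower conversion”. The flasks gave epsilon 31.6 %, theta 24.6 %, beta 42.6 % and alpha 35.2 %, so beta led, against my 43.8 % for beta and 25.5 % for theta.

    starting material + reagent + catalyst → target + catalyst, rate k1*[starting material]*[reagent]*[catalyst]/(1 + ([starting material]/sat1)) (0.160 M, k = 11.0 M⁻² h⁻¹)
    target → over-reaction product (k = 0.0120 h⁻¹)

In beta, half of the turnover into target was done by 4.64 d, so the middle mole of target had stood 3.36 d at the end, longer than the half-life of target, 2.4 d, and λ = 0.289 d⁻¹ leaves 37.9 % of such a mole. On the neighbour of beta with a quarter of the catalyst, λ scaled in proportion for the reagent's step gave 70.3 % of the reagent free at the end, and that flask held 68.7 %.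

The runs are calculated on assumed constants.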